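**Retrosynthetic overview**
1. Ring A is attached last: the bond between the C=N carbon of ring B and ring A is cut to an imidoyl triflate of a spiro-lactam and boronic acid 9. Before that, the 12-membered ansa ring is opened at the C5–CH2 bond of ring C (acylation, then C=O to CH2).
2. Feature on which the strategy rests: the spiro carbon C2, shared by the oxane (ring D) and ring B, carries the ring oxygen O1 and the ring B nitrogen and is bonded to the C(OMe)=CH–C(ring A)=N chain. Taking the nitrogen out leaves a 3-methoxycyclobutenone spiro-fused at C2.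
3. Key disconnection: that cyclobutenone is cut at C2–C(OMe) and CH–C(=O) into a ketene centred on C2 (from acid chloride 23) and methoxyacetylene 22.
4. Acid chloride 23 comes from δ-lactone 15 by one-carbon homologation (methylenation, hydroboration, oxidation). Lactone 15 comes from (S)-propylene oxide through unsaturated lactone 6, Suzuki coupling with 9 (ring C) and copper-catalysed 1,4-addition of the C7 chain.
5. Order of ring formation: ring D (metathesis) → ring C attached preformed → cyclobutenone (key [2+2]) → ring B (nitrogen insertion) → ansa ring → ring A attached preformed.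

Key step: step 13

Numbering used below: oxane ring D = O1, C2 (spiro), C3 (ring C pyrrolyl), C4 (chain), C5, C6 (methyl); ring A = terminal pyrrole, ring B = methoxy-2H-pyrrole, ring C = bridged pyrrole; TIPS = tri(propan-2-yl)silyl.

Remark on the chemistry: C2 of 18, 19 and 23 is a transient stereocentre that is erased in ketene 24. It is drawn as the epimer expected from hydroboration on the face opposite the C3 pyrrolyl group (2,3-cis); its epimer would serve equally.

**Route**

Step 1
Reactants: 1 (S)-propylene oxide; 2 vinylmagnesium bromide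
Product: 3 (S)-pent-4-en-2-ol
Conditions: CuI (10 mol%), THF, −30 → 0 °C; aq NH4Cl
Reagents that add atoms: none
Why: Copper-catalysed SN2 opening of the epoxide by the vinyl Grignard reagent takes place at the unsubstituted CH2, so the stereocentre of 1 is untouched and becomes C6 (S) of ring D.

Step 2
Reactants: 3 (S)-pent-4-en-2-ol; 4 acryloyl chloride
Product: 5 (S)-pent-4-en-2-yl acrylate
Conditions: Et3N, DMAP (5 mol%), CH2Cl2, 0 °C
Reagents that add atoms: none
Why: Ordinary O-acylation of a secondary alcohol by an acid chloride, which does not involve the stereocentre.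

Step 3
Reactants: 5 (S)-pent-4-en-2-yl acrylate
Product: 6 (S)-6-methyl-5,6-dihydro-2H-pyran-2-one
Conditions: second-generation Grubbs catalyst RuCl2(=CHPh)(H2IMes)(PCy3) (2 mol%), CH2Cl2 (0.02 M), 40 °C
Reagents that add atoms: none
Why: Ring-closing metathesis of an acrylate with a terminal alkene closes the six-membered unsaturated lactone (ring D) and is driven by loss of ethene.

Step 4
Reactants: 6 (S)-6-methyl-5,6-dihydro-2H-pyran-2-one
Product: 8 (S)-3-bromo-6-methyl-5,6-dihydro-2H-pyran-2-one, via trans-dibromo lactone 7 (not isolated)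
Conditions: Br2, CH2Cl2, 0 °C; then Et3N, 0 °C → rt
Reagents that add atoms: bromine, BrBr
Why: Bromine adds across the enoate and Et3N then removes the acidic C3–H with loss of the C4 bromide (E2), which gives the α-bromo enoate regioselectively without touching C6.

Step 5
Reactants: 8 (S)-3-bromo-6-methyl-5,6-dihydro-2H-pyran-2-one; 9 [1-(tert-butoxycarbonyl)pyrrol-2-yl]boronic acid
Product: 10 tert-butyl 2-[(6S)-6-methyl-2-oxo-5,6-dihydro-2H-pyran-3-yl]pyrrole-1-carboxylate
Conditions: Pd(OAc)2 (3 mol%), SPhos (6 mol%), K3PO4, THF/H2O (10:1), 40 °C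
Reagents that add atoms: none
Why: Suzuki–Miyaura coupling of a vinyl bromide with a heteroarylboronic acid; the active biarylphosphine catalyst works at 40 °C, which limits protodeboronation of 9 and hydrolysis of the lactone.

Step 6
Reactants: 11 7-bromoheptan-1-ol
Product: 12 (7-bromoheptyloxy)tri(propan-2-yl)silane
Conditions: TIPSCl, imidazole, DMF, rt
Reagents that add atoms: chlorotri(propan-2-yl)silane, CC(C)[Si](Cl)(C(C)C)C(C)C
Why: Silylation of the primary alcohol gives an ether that survives Grignard formation and every step up to step 15.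

Step 7
Reactants: 12 (7-bromoheptyloxy)tri(propan-2-yl)silane; 10 tert-butyl 2-[(6S)-6-methyl-2-oxo-5,6-dihydro-2H-pyran-3-yl]pyrrole-1-carboxylate
Product: 15 tert-butyl 2-[(3S,4S,6S)-6-methyl-2-oxo-4-(7-TIPSO-heptyl)oxan-3-yl]pyrrole-1-carboxylate, via Grignard reagent 13 (not isolated), via bromomagnesium enolate 14 (not isolated)
Conditions: 12, Mg turnings, THF, 50 °C; then CuI (20 mol%), 10, THF, −40 → 0 °C; aq NH4Cl; then DBU (0.2 equiv), CH2Cl2, rt
Reagents that add atoms: none
Why: Copper-catalysed 1,4-addition of the Grignard reagent to the unsaturated δ-lactone occurs at C4 on the face opposite the C6 methyl (axial attack on the half-chair with pseudo-equatorial methyl, giving 4,6-trans, C4 S), and C3 (S) is set by protonation of enolate 14 and DBU equilibration of the acidic C3–H to the more stable 3,4-trans isomer.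

Step 8
Reactants: 15 lactone
Product: 16 tert-butyl 2-[(3S,4S,6S)-6-methyl-2-methylidene-4-(7-TIPSO-heptyl)oxan-3-yl]pyrrole-1-carboxylate
Conditions: Cp2TiMe2 (2.5 equiv), toluene, 70 °C, dark; filtration through basic Al2O3
Reagents that add atoms: dimethyltitanocene Cp2TiMe2, C[Ti](C)(C1C=CC=C1)C1C=CC=C1
Why: Petasis methylenation, in which Cp2Ti=CH2 (formed by loss of methane) adds to the lactone carbonyl and the oxatitanacyclobutane collapses to the exocyclic enol ether under non-basic conditions, so C3 is not epimerised and the hindered carbamate carbonyl is left alone.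

Step 9
Reactants: 16 exocyclic enol ether
Product: 18 tert-butyl 2-[(2S,3S,4S,6S)-2-(hydroxymethyl)-6-methyl-4-(7-TIPSO-heptyl)oxan-3-yl]pyrrole-1-carboxylate, via B-alkyl-9-BBN borane 17 (not isolated)
Conditions: 9-BBN, THF, 0 °C → rt; then NaBO3·4H2O, THF/H2O, rt
Reagents that add atoms: sodium perborate, B(=O)O[O-].[Na+]
Why: Hydroboration of the enol ether puts boron on the terminal carbon (β to oxygen) and hydrogen on C2 from the face opposite the C3 pyrrolyl group, so the hydroxymethyl group ends cis to it after mild perborate oxidation with retention; this centre is erased again in step 13.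

Step 10
Reactants: 18 primary alcohol
Product: 19 (2S,3S,4S,6S)-3-[1-(tert-butoxycarbonyl)pyrrol-2-yl]-6-methyl-4-(7-TIPSO-heptyl)oxane-2-carboxylic acid
Conditions: PhI(OAc)2 (2.5 equiv), TEMPO (20 mol%), MeCN/pH 7 aqueous buffer (1:1), rt
Reagents that add atoms: water, O
Why: Oxoammonium (TEMPO/PhI(OAc)2) oxidation takes the primary alcohol to the aldehyde and, through its hydrate, to the acid under neutral conditions that leave the TIPS ether and the N-Boc pyrrole intact.

Step 11
Reactants: 20 chloroacetaldehyde dimethyl acetal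
Product: 22 methoxyacetylene, via sodium methoxyacetylide 21 (not isolated)
Conditions: NaNH2 (3 equiv), liquid NH3, −33 °C; then cold saturated aq NaCl; distilled into CH2Cl2 at −78 °C
Reagents that add atoms: none
Why: Two amide-induced eliminations (methanol, then HCl through 2-chlorovinyl methyl ether) give the alkyne, which is held as its sodium acetylide until the aqueous quench; this is the established preparation of the ynol ether.

Step 12
Reactants: 19 carboxylic acid
Product: 23 (2S,3S,4S,6S)-3-[1-(tert-butoxycarbonyl)pyrrol-2-yl]-6-methyl-4-(7-TIPSO-heptyl)oxane-2-carbonyl chloride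
Conditions: 1-chloro-N,N,2-trimethylprop-1-en-1-amine (1.2 equiv), CH2Cl2, 0 °C → rt; used crude
Reagents that add atoms: 1-chloro-N,N,2-trimethylprop-1-en-1-amine, CC(C)=C(Cl)N(C)C
Why: The α-chloroenamine turns the acid into the acid chloride through an acyloxyiminium chloride without releasing HCl, so the Boc group and the silyl ether survive.

Step 13
Reactants: 23 oxane-2-carbonyl chloride; 22 methoxyacetylene
Product: 25 tert-butyl 2-[(4R,6S,8S,9S)-3-methoxy-6-methyl-1-oxo-8-(7-TIPSO-heptyl)-5-oxaspiro[3.5]non-2-en-9-yl]pyrrole-1-carboxylate, via alkoxyketene 24 (not isolated)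
Conditions: 22 (6 equiv), Et3N (2.5 equiv), CH2Cl2, sealed vessel, slow addition of 23 at 0 °C, then rt
Reagents that add atoms: none
Why: Et3N removes HCl from 23 to give alkoxyketene 24, whose carbonyl carbon is attacked in the ketene plane by the nucleophilic CH terminus of methoxyacetylene; the zwitterion formed (enolate at C2, methoxy-stabilised vinyl cation) then collapses by C2–C(OMe) bond formation, a stepwise formal [2+2]. The closest known reaction type is the cycloaddition of ketenes generated from acid chlorides and Et3N with alkoxyacetylenes to give 3-alkoxycyclobutenones. The one ring closed is the four-membered enone, by 4-exo attack of the C2 enolate carbon on the cationic carbon, which makes C2 the spiro atom shared with ring D. The new stereocentre C2 is set by substrate control: the C2–C(OMe) bond forms on the face opposite the adjacent C3 N-Boc-pyrrolyl group, which is also the face opposite the C6 methyl, so the carbonyl carbon (later the nitrogen) ends cis to the pyrrolyl group as in the target. The step needs regioselectivity (methoxy-bearing carbon bonded to C2), which the polarity of the ynol ether provides, and chemoselectivity, which is secured because the pyrrole is deactivated as its N-Boc derivative and the chain oxygen is a silyl ether, so nothing else in 23 traps the ketene.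

Step 14
Reactants: 25 spiro-cyclobutenone
Product: 27 tert-butyl 2-[(5R,7S,9S,10S)-4-methoxy-7-methyl-2-oxo-9-(7-TIPSO-heptyl)-6-oxa-1-azaspiro[4.5]dec-3-en-10-yl]pyrrole-1-carboxylate, via oxime O-mesitylenesulfonate 26 (not isolated)
Conditions: MSH (1.3 equiv), CH2Cl2, 0 °C → rt; then basic Al2O3, MeOH, rt
Reagents that add atoms: O-(mesitylsulfonyl)hydroxylamine (MSH), Cc1cc(C)c(c(C)c1)S(=O)(=O)ON
Why: Proposed new method: MSH should condense with the strained cyclobutenone carbonyl to give oxime sulfonate 26 with the leaving group on the less hindered side, anti to the quaternary C2, after which the electron-rich α-alkoxy carbon C2 migrates from carbon to nitrogen with retention as the sulfonate leaves and water captures the nitrilium ion as the lactam; the closest known reaction type is the Beckmann ring expansion of saturated cyclobutanones to γ-lactams with this reagent, here extended to a 3-alkoxycyclobutenone (a vinylogous ester).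

Step 15
Reactants: 27 spiro-lactam
Product: 28 primary alcohol (27 with the chain end as CH2OH)
Conditions: HF·pyridine, pyridine, THF, 0 °C → rt
Reagents that add atoms: none
Why: Fluoride cleaves the Si–O bond of the primary TIPS ether, and the pyridine buffer keeps the N-Boc group, the enol ether and the N,O-spiro centre intact.

Step 16
Reactants: 28 primary alcohol
Product: 29 carboxylic acid (chain end CO2H, six CH2 groups between C9 of the spiro-lactam and the carboxyl carbon)
Conditions: PhI(OAc)2 (2.5 equiv), TEMPO (20 mol%), MeCN/pH 7 aqueous buffer (1:1), rt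
Reagents that add atoms: water, O
Why: The same oxoammonium oxidation as in step 10 takes the alcohol through the aldehyde hydrate to the acid while the pyrrole is still deactivated by its Boc group against oxidation.

Step 17
Reactants: 29 N-Boc acid
Product: 30 acid with free NH pyrrole (ring C)
Conditions: NaOMe (4 equiv), MeOH/THF, rt; then aq NaH2PO4 (pH 5)
Reagents that add atoms: none
Why: Methoxide attacks the carbamate carbonyl and expels the pyrrolide anion (N-Boc pyrroles behave as activated N-acyl azoles), while the lactam and the vinylogous carbamate are inert, which frees the pyrrole for acylation.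

Step 18
Reactants: 30 pyrrole acid
Product: 32 macrocyclic keto-lactam (the chain carbonyl bonded to C5 of ring C; 12-membered ansa ring; stereocentres as in 27), via mixed trifluoroacetic anhydride 31 (not isolated)
Conditions: TFAA (1.2 equiv), CH2Cl2 (1 mM), 0 °C → rt; aq NaHCO3
Reagents that add atoms: none
Why: Intramolecular Friedel–Crafts acylation in which acyl trifluoroacetate 31 acylates the free α-position C5 of the 2-alkylpyrrole, the most nucleophilic carbon in the molecule, with high dilution favouring the ansa ring over oligomers; the spiro-lactam should tolerate the acid because a cation at C2 would be stabilised neither by the amide nitrogen nor by the methoxy group.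

Step 19
Reactants: 32 macrocyclic keto-lactam
Product: 35 macrocyclic lactam (C=O next to ring C reduced to CH2), via pyrrolylcarbinol 33 (not isolated), via azafulvene 34 (not isolated)
Conditions: NaBH4 (10 equiv), i-PrOH, reflux
Reagents that add atoms: none
Why: Borohydride reduces the 2-acylpyrrole to carbinol 33, which ionises in hot isopropanol through the pyrrole nitrogen to azafulvene 34 and takes a second hydride at the exocyclic carbon (the known deoxygenation of 2-acylpyrroles), the lactam being inert to NaBH4.

Step 20
Reactants: 35 macrocyclic lactam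
Product: 36 imidoyl triflate (ring B as N=C(OTf)–CH=C(OMe)–C spiro)
Conditions: Tf2O (1.2 equiv), 2,6-di-tert-butyl-4-methylpyridine (2 equiv), CH2Cl2, −78 → 0 °C; used directly
Reagents that add atoms: trifluoromethanesulfonic anhydride, O=S(=O)(OS(=O)(=O)C(F)(F)F)C(F)(F)F
Why: O-sulfonylation of the secondary lactam (amide activation) gives the imidoyl triflate; at −78 °C the lactam oxygen should react faster than the carbons of ring C, and the hindered base keeps the medium non-acidic.

Step 21
Reactants: 36 imidoyl triflate; 9 [1-(tert-butoxycarbonyl)pyrrol-2-yl]boronic acid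
Product: 37 N-Boc-premarineosin A (Boc on the ring A nitrogen)
Conditions: Pd(PPh3)4 (10 mol%), K3PO4, 1,4-dioxane/H2O (20:1), 60 °C
Reagents that add atoms: none
Why: Suzuki–Miyaura coupling of the imidoyl triflate with the 2-pyrrolylboronic acid under zerovalent palladium catalysis, the bond construction used to attach ring A to methoxypyrrolinone-derived triflates in prodiginine chemistry, forms the ring B–ring A bond without touching a stereocentre.

Step 22
Reactants: 37 N-Boc-premarineosin A
Product: 38 premarineosin A
Conditions: NaOMe, MeOH/THF, rt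
Reagents that add atoms: none
Why: Methoxide cleaves the pyrrole N-Boc group under basic conditions, which avoids the acid-promoted opening of the spiro-iminal that would scramble C2.

**Compound list**
1 | (S)-propylene oxide | C[C@H]1CO1 | starting material
2 | vinylmagnesium bromide | C=C[Mg]Br | starting material
3 | (S)-pent-4-en-2-ol | C[C@H](O)CC=C | intermediate
4 | acryloyl chloride | C=CC(=O)Cl | starting material
5 | (S)-pent-4-en-2-yl acrylate | C=CC(=O)O[C@@H](C)CC=C | intermediate
6 | (S)-6-methyl-5,6-dihydro-2H-pyran-2-one | O=C1O[C@@H](C)CC=C1 | intermediate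
7 | (6S)-3,4-dibromo-6-methyloxan-2-one (3,4-trans, both diastereomers) | O=C1O[C@@H](C)CC(Br)C1Br | intermediate (not isolated)
8 | (S)-3-bromo-6-methyl-5,6-dihydro-2H-pyran-2-one | O=C1O[C@@H](C)CC=C1Br | intermediate
9 | [1-(tert-butoxycarbonyl)pyrrol-2-yl]boronic acid | OB(O)c1cccn1C(=O)OC(C)(C)C | starting material
10 | tert-butyl 2-[(6S)-6-methyl-2-oxo-5,6-dihydro-2H-pyran-3-yl]pyrrole-1-carboxylate | O=C1O[C@@H](C)CC=C1c2cccn2C(=O)OC(C)(C)C | intermediate
11 | 7-bromoheptan-1-ol | OCCCCCCCBr | starting material
12 | (7-bromoheptyloxy)tri(propan-2-yl)silane | BrCCCCCCCO[Si](C(C)C)(C(C)C)C(C)C | intermediate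
13 | [7-(TIPS-oxy)heptyl]magnesium bromide | Br[Mg]CCCCCCCO[Si](C(C)C)(C(C)C)C(C)C | intermediate (not isolated)
14 | bromomagnesium enolate of lactone 15 (C2=C3 enolate; 4S,6S) | Br[Mg]OC1O[C@@H](C)C[C@H](CCCCCCCO[Si](C(C)C)(C(C)C)C(C)C)C=1c2cccn2C(=O)OC(C)(C)C | intermediate (not isolated)
15 | tert-butyl 2-[(3S,4S,6S)-6-methyl-2-oxo-4-(7-TIPSO-heptyl)oxan-3-yl]pyrrole-1-carboxylate | O=C1O[C@@H](C)C[C@H](CCCCCCCO[Si](C(C)C)(C(C)C)C(C)C)[C@H]1c2cccn2C(=O)OC(C)(C)C | intermediate
16 | tert-butyl 2-[(3S,4S,6S)-6-methyl-2-methylidene-4-(7-TIPSO-heptyl)oxan-3-yl]pyrrole-1-carboxylate | C=C1O[C@@H](C)C[C@H](CCCCCCCO[Si](C(C)C)(C(C)C)C(C)C)[C@H]1c2cccn2C(=O)OC(C)(C)C | intermediate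
17 | B-alkyl-9-BBN adduct of 16 (boron on the exocyclic CH2; 2S,3S,4S,6S) | C1CCC2CCCC1B2C[C@H]3O[C@@H](C)C[C@H](CCCCCCCO[Si](C(C)C)(C(C)C)C(C)C)[C@H]3c4cccn4C(=O)OC(C)(C)C | intermediate (not isolated)
18 | tert-butyl 2-[(2S,3S,4S,6S)-2-(hydroxymethyl)-6-methyl-4-(7-TIPSO-heptyl)oxan-3-yl]pyrrole-1-carboxylate | OC[C@H]1O[C@@H](C)C[C@H](CCCCCCCO[Si](C(C)C)(C(C)C)C(C)C)[C@H]1c2cccn2C(=O)OC(C)(C)C | intermediate
19 | (2S,3S,4S,6S)-3-[1-(tert-butoxycarbonyl)pyrrol-2-yl]-6-methyl-4-(7-TIPSO-heptyl)oxane-2-carboxylic acid | OC(=O)[C@H]1O[C@@H](C)C[C@H](CCCCCCCO[Si](C(C)C)(C(C)C)C(C)C)[C@H]1c2cccn2C(=O)OC(C)(C)C | intermediate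
20 | chloroacetaldehyde dimethyl acetal | COC(CCl)OC | starting material
21 | sodium methoxyacetylide | [Na+].[C-]#COC | intermediate (not isolated)
22 | methoxyacetylene | COC#C | intermediate
23 | (2S,3S,4S,6S)-3-[1-(tert-butoxycarbonyl)pyrrol-2-yl]-6-methyl-4-(7-TIPSO-heptyl)oxane-2-carbonyl chloride | O=C(Cl)[C@H]1O[C@@H](C)C[C@H](CCCCCCCO[Si](C(C)C)(C(C)C)C(C)C)[C@H]1c2cccn2C(=O)OC(C)(C)C | intermediate
24 | tert-butyl 2-[(3S,4S,6S)-6-methyl-2-(oxomethylidene)-4-(7-TIPSO-heptyl)oxan-3-yl]pyrrole-1-carboxylate (ketene) | O=C=C1O[C@@H](C)C[C@H](CCCCCCCO[Si](C(C)C)(C(C)C)C(C)C)[C@H]1c2cccn2C(=O)OC(C)(C)C | intermediate (not isolated)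
25 | tert-butyl 2-[(4R,6S,8S,9S)-3-methoxy-6-methyl-1-oxo-8-(7-TIPSO-heptyl)-5-oxaspiro[3.5]non-2-en-9-yl]pyrrole-1-carboxylate | COC1=CC(=O)[C@]12O[C@@H](C)C[C@H](CCCCCCCO[Si](C(C)C)(C(C)C)C(C)C)[C@H]2c3cccn3C(=O)OC(C)(C)C | intermediate
26 | oxime O-(2,4,6-trimethylbenzenesulfonate) of 25 (sulfonyloxy group anti to the spiro carbon) | COC1=C/C(=N\OS(=O)(=O)c4c(C)cc(C)cc4C)[C@]12O[C@@H](C)C[C@H](CCCCCCCO[Si](C(C)C)(C(C)C)C(C)C)[C@H]2c3cccn3C(=O)OC(C)(C)C | intermediate (not isolated)
27 | tert-butyl 2-[(5R,7S,9S,10S)-4-methoxy-7-methyl-2-oxo-9-(7-TIPSO-heptyl)-6-oxa-1-azaspiro[4.5]dec-3-en-10-yl]pyrrole-1-carboxylate | COC1=CC(=O)N[C@]12O[C@@H](C)C[C@H](CCCCCCCO[Si](C(C)C)(C(C)C)C(C)C)[C@H]2c3cccn3C(=O)OC(C)(C)C | intermediate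
28 | spiro-lactam alcohol (27 with 7-hydroxyheptyl at C9) | COC1=CC(=O)N[C@]12O[C@@H](C)C[C@H](CCCCCCCO)[C@H]2c3cccn3C(=O)OC(C)(C)C | intermediate
29 | spiro-lactam acid (6-carboxyhexyl at C9, N-Boc pyrrole) | COC1=CC(=O)N[C@]12O[C@@H](C)C[C@H](CCCCCCC(=O)O)[C@H]2c3cccn3C(=O)OC(C)(C)C | intermediate
30 | spiro-lactam acid with free NH pyrrole | COC1=CC(=O)N[C@]12O[C@@H](C)C[C@H](CCCCCCC(=O)O)[C@H]2c3ccc[nH]3 | intermediate
31 | mixed anhydride of 30 with trifluoroacetic acid | COC1=CC(=O)N[C@]12O[C@@H](C)C[C@H](CCCCCCC(=O)OC(=O)C(F)(F)F)[C@H]2c3ccc[nH]3 | intermediate (not isolated)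
32 | macrocyclic keto-lactam (2-acylpyrrole, ring C 2,5-bridged) | COC1=CC(=O)N[C@]12O[C@@H](C)C[C@@H]1CCCCCCC(=O)c3ccc([nH]3)[C@H]12 | intermediate
33 | macrocyclic pyrrolylcarbinol (both carbinol epimers) | COC1=CC(=O)N[C@]12O[C@@H](C)C[C@@H]1CCCCCCC(O)c3ccc([nH]3)[C@H]12 | intermediate (not isolated)
34 | macrocyclic azafulvene (2-alkylidene-2H-pyrrole) | COC1=CC(=O)N[C@]12O[C@@H](C)C[C@@H]1CCCCCCC=C3C=CC(=N3)[C@H]12 | intermediate (not isolated)
35 | macrocyclic spiro-lactam (ring A missing, ring B as lactam) | COC1=CC(=O)N[C@]12O[C@@H](C)C[C@@H]1CCCCCCCc3ccc([nH]3)[C@H]12 | intermediate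
36 | macrocyclic imidoyl triflate | COC1=CC(OS(=O)(=O)C(F)(F)F)=N[C@]12O[C@@H](C)C[C@@H]1CCCCCCCc3ccc([nH]3)[C@H]12 | intermediate
37 | N-Boc-premarineosin A (Boc on ring A nitrogen) | COC1=CC(c2cccn2C(=O)OC(C)(C)C)=N[C@]12O[C@@H](C)C[C@@H]1CCCCCCCc3ccc([nH]3)[C@H]12 | intermediate
38 | premarineosin A | COC1=CC(c2ccc[nH]2)=N[C@]12O[C@@H](C)C[C@@H]1CCCCCCCc3ccc([nH]3)[C@H]12 | target

**Step count**
Total: 22 steps. Longest linear sequence: 20 steps (steps 1–5, 7–10, 12–22); steps 6 and 11 are side branches.

**Steps most likely to fail**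

1. Step 14 (the step labelled as a proposed new method). The aminating reagent may attack the methoxy-bearing β-carbon of the vinylogous ester by addition–elimination instead of condensing at the carbonyl. Alternatively the oxime sulfonate may fragment at the oxygen-stabilised C2 (to an oxocarbenium ion and a nitrile) instead of undergoing the 1,2-shift. The fallback uses known reaction types only, sets out from 25 and comes back at 27. Baeyer–Villiger oxidation of 25 (mCPBA, NaHCO3, CH2Cl2, 0 °C) would insert oxygen where nitrogen was wanted, the same α-alkoxy carbon migrating with retention, to give spiro-butenolide F1. Aminolysis of this acylal lactone with the aluminium amide Me2AlNH2 (from AlMe3 and NH4Cl, CH2Cl2) would open it to the (E)-3-methoxyacrylamide lactol F2. Acid-catalysed cyclodehydration (camphorsulfonic acid cat., 4 Å molecular sieves, CH2Cl2) would then close the amide nitrogen onto the oxocarbenium ion at C2 and give 27. In this variant the spiro centre would be set in the last operation under thermodynamic control, so the epimer ratio would have to be established and the unwanted epimer recycled under the same acid.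

2. Step 13 (key step). Dehydrochlorination of the hindered tertiary α-alkoxy acid chloride may be slow. The ketene may dimerise or be consumed by acylammonium pathways before the volatile, only moderately nucleophilic alkyne intercepts it. The facial bias at C2 may also be insufficient. The fallback sets out from 23 and comes back at 25. Ketene 24 would be generated in the same way but trapped with 1,1-dimethoxyethene (3 equiv, CH2Cl2, −20 °C → rt), a much stronger and non-volatile π-nucleophile, in a ketene–ketene acetal [2+2] at the saturated oxidation level to give the 3,3-dimethoxy spiro-cyclobutanone F3. Loss of methanol (pyridinium p-toluenesulfonate cat., toluene, 60 °C) would then unveil the enol ether and return cyclobutenone 25.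

3. Step 18. Intermolecular acylation may lead to oligomers. A β-position of ring C may be attacked instead of C5. The anhydride may trifluoroacetylate the pyrrole, and the acid may erode the enol ether. The fallback sets out from 30 and comes back at 32, and replaces electrophilic substitution under acid by acyl transfer under base. Acid 30 would be converted with 2,2'-dipyridyl disulfide and PPh3 (CH2Cl2, rt) into the S-(pyridin-2-yl) thioester F4. Slow addition of F4 to the hindered amide base MgCl(TMP)·LiCl (TMP = 2,2,6,6-tetramethylpiperidide, 2.5 equiv, toluene, −78 °C → rt, high dilution) would magnesiate the pyrrole nitrogen. The thioester would then be delivered to the adjacent α-carbon C5 through a magnesium chelate with the pyridine nitrogen, the known regiospecific 2-acylation of pyrrolylmagnesium halides, to give 32.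

**Further compounds**
F1 | step 14 | spiro-butenolide (25 with O inserted between C=O and the spiro carbon; 4-methoxy-1,6-dioxaspiro[4.5]dec-3-en-2-one core) | COC1=CC(=O)O[C@]12O[C@@H](C)C[C@H](CCCCCCCO[Si](C(C)C)(C(C)C)C(C)C)[C@H]2c3cccn3C(=O)OC(C)(C)C
F2 | step 14 | (E)-3-methoxy-3-(2-hydroxyoxan-2-yl)prop-2-enamide lactol (both anomers) | NC(=O)/C=C(OC)\C1(O)O[C@@H](C)C[C@H](CCCCCCCO[Si](C(C)C)(C(C)C)C(C)C)[C@H]1c2cccn2C(=O)OC(C)(C)C
F3 | step 13 | 3,3-dimethoxy spiro-cyclobutanone (3,3-dimethoxy-5-oxaspiro[3.5]nonan-1-one core) | COC1(OC)CC(=O)[C@]12O[C@@H](C)C[C@H](CCCCCCCO[Si](C(C)C)(C(C)C)C(C)C)[C@H]2c3cccn3C(=O)OC(C)(C)C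
F4 | step 18 | S-(pyridin-2-yl) thioester of acid 30 | COC1=CC(=O)N[C@]12O[C@@H](C)C[C@H](CCCCCCC(=O)Sc4ccccn4)[C@H]2c3ccc[nH]3
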